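The data were computed for substances that don't exist; noise was put on by code.

In the red flask free monomer has lost 87.6% of its charge by 15.0 h, far more than the 4.0% standing as monomer in chains, so we read the loss as mostly quenching by protic impurity.

| setting | red | green | flask |
|---|---|---|---|
| free monomer | 0.050 M | 0.050 M | 0.050 M |
| protic impurity | 0.050 M | 0.10 M | 0.0500 M |
| initiator | 0.25 mM | 0.25 mM | 0.25 mM |
| stray impurity | 85 µM | 85 µM | 85 µM |
| remark | the very flask that is asked about, followed so far | run made earlier |  |
| time |  |  | 40 h |

| run | time / h | monomer in chains / % | free monomer / % |
|---|---|---|---|
| red | 1.33 | 0 | 65.6 |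
| red | 2.50 | 1.6 | 51.1 |
| red | 5.00 | 0.8 | 32.5 |
| red | 8.00 | 2.4 | 23.3 |
| red | 15.0 | 4.0 | 12.4 |
| green | 1.33 | 0.7 | 43.3 |
| green | 4.00 | 1.0 | 12.8 |
| green | 8.00 | 0.4 | 3.0 |
| green | 12.0 | 0 | 1.8 |
| green | 15.0 | 0 | 0.8 |

(standard deviation of a reading: 0.5 percentage points)

- the average divides the monomer in chains by the number of chains begun, living and dead together
- what may be going on: free monomer + initiator -> living end + monomer in chains; free monomer + living end -> monomer in chains + living end; monomer in chains + living end -> free monomer + living end; initiator + stray impurity -> spent initiator A; free monomer + initiator -> spent initiator B; protic impurity + free monomer -> quenched substrate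
- the earlier runs do not show the number of chains; that part of a forecast is a guess

* average number of monomer units in a chain (chains begun, living or dead) at 40 h
* part of the free monomer that has reacted at 40 h

Red charges equal amounts of free monomer and protic impurity, so the two fall together. The inverse of the fraction left, less one, divided by time should then stay nearly constant, and we freeze it. Down the red table it reads 0.394 h⁻¹ at 1.33 h, 0.415 h⁻¹ at 5.00 h and 0.411 h⁻¹ at 8.00 h, the value we keep.

Now the chains column. Red's monomer in chains reads 2.4% and then 4.0% as free monomer comes down to 12.4%, but green's reads 1.0% and then 0.4% at 3.0% free monomer, and later 0%. So we read a level of free monomer below which chains give back more monomer than they take up: the turning level, the field's equilibrium monomer, which these scattered readings put near 12.4%.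

The frozen rate leaves red 5.73% free monomer at 40 h, so c is about 94.3%. The frozen rate brings red to the turning level near 17.2 h, earlier than 40 h, so we expect monomer in chains at 40 h to stand below the 4.0% read at 15.0 h. Spreading 4.0% over the 0.165 mM of initiator beyond the stray impurity's charge gives 12.1. Fewer chains raise that figure and less monomer in chains lowers it, so we commit to a dp of about that size, as a guess, since the number of chains is not shown.

The forecast gives dp 25 and c 95%, and on chains it goes the other way from us: “By 40 h I expect about 5% in chains”

The flask gives dp 7.24 and c 94.1%.

    free monomer + initiator → living end + monomer in chains (k = 0.0511 M⁻¹ min⁻¹)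
    free monomer + living end → monomer in chains + living end, rate k2*[living end]*[free monomer] (k = 3.45 M⁻¹ min⁻¹)
    monomer in chains + living end → free monomer + living end, rate k3*[living end] as long as [monomer in chains] is above zero (k = 0.0192 min⁻¹)
    initiator + stray impurity → spent initiator A (k = 140 M⁻¹ min⁻¹)
    free monomer + initiator → spent initiator B (k = 0.00671 M⁻¹ min⁻¹)
    protic impurity + free monomer → quenched substrate (k = 0.128 M⁻¹ min⁻¹)

At 40.0 h the red flask holds 5.88% free monomer, under the turning level, and its monomer in chains stands at 1.49%, down from 3.05% at 20.0 h. A neighbour flask charged with 0.013 M of protic impurity stands at 34.1% free monomer at the same time, above the turning level, with 39.9% monomer in chains and a dp of 140.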